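No rate constant stands among what we have, so we reckon from the spring run's readings instead, solving at both ends of the protic impurity scale and joining them.

| setting | spring | flask |
|---|---|---|
| substrate | 2 M | 2.0 M |
| partner | 0.95 equiv | 0.950 equiv |
| protic impurity | 0.84 M | 0.600 M |
| initiator | 9.4 mol% | 9.4 mol% |
| remark | run made earlier |  |
| time |  | 1.0 h |

spring run (percent of the substrate charged)

| time / min | chain carrier / % | target / % | substrate / % |
|---|---|---|---|
| 6.00 | 0 | 78.1 | 20.9 |
| 15.0 | 0.8 | 85.3 | 13.5 |
| 20.0 | 0 | 85.6 | 12.3 |
| 30.0 | 0 | 85.7 | 12.3 |
| 40.0 | 0.8 | 85.8 | 12.6 |
| 50.0 | 0 | 85.6 | 12.9 |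

(scatter of a reading: 0.5 percentage points)

- what was read earlier has a scatter of 0.5 percentage points, one standard deviation
- no earlier run changes the charge of protic impurity; that part of a forecast is a guess

- the species in which most of what was charged as substrate, at 1.0 h sits (target / chain carrier / substrate)
- the largest share itself, whichever of these holds it, in percent of the substrate charged

On the spring run's ladder, the chain carrier comes first: it never reads above 0.8%, with a scatter of 0.5 percentage points, so we treat it as a short-lived intermediate in steady state, used about as fast as it is made. Next comes the chain, with target at 78.1% after 6.00 min and 85.6% after 20.0 min. Then comes a plateau: target still reads 85.6% at 50.0 min, with substrate near 12.3%. The flask's 1.0 h is longer than that approach, so we reckon its end state, not a rate.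

The spring run's partner allows 95.0% target, yet 85.7% is read, and we call the difference, 9.30%, the partner gap: partner charged that never became target. We take partner as the limiting reagent and the gap as its loss to protic impurity. That is our assumption, since no earlier run changes that charge. One end is no impurity and no gap, the other 0.84 M and the spring gap. A straight line between them gives the flask, at 0.600 M, target 88.4%, and substrate 9.64%, so target leads.

The forecast says target at 91%, higher than our figure, on different grounds: “The carrier is therefore being killed, not starved of partner.”

The flask gives target, at 88.3%, with substrate at 9.24% and partner at 0%; the forecast stands within its margin.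

    partner → decomposition product (k = 3.53 × 10⁻⁷ s⁻¹)
    2 chain carrier → ended chains (k = 8.90 × 10⁶ M⁻¹ s⁻¹)
    partner + chain carrier → target + initiating radical (k = 6980 M⁻¹ s⁻¹)
    substrate + initiating radical ⇌ chain carrier (K = 73000 M⁻¹, k = 3920 M⁻¹ s⁻¹)
    initiator → 2 initiating radical (k = 3.87 × 10⁻⁵ s⁻¹)
    partner + protic impurity → quenched reagent (k = 8.97 × 10⁻⁴ M⁻¹ s⁻¹)

Quenched reagent in the flask stands at 0.134 M, which is 6.68% of the substrate charged, beside a scaled gap of 6.64%. A neighbour flask charged with 0.15 M of protic impurity has a scaled gap of 1.66%, which leaves target at 93.3%. That neighbour holds 0.0350 M of quenched reagent, partner at 0%, and ends with target at 93.2%.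

The earlier runs and the new flask were computed on assumed constants; the scatter is artificial.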